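The pitfall in a flask of two phases is to count the reagent charged as if the substrate met it at once, and to count a target molecule as safe once it is made.

    reagent in the reaction phase ⇌ reagent in the second phase, rate k1*([reagent in the reaction phase] - [reagent in the second phase]/K1) per volume of the first phase (K1 = 1.8, k1 = 0.046 s⁻¹)
    substrate + reagent in the reaction phase → target (k2 = 11 M⁻¹ s⁻¹)
    target ⇌ product in the second phase, rate k3*([target] - [product in the second phase]/K3) per volume of the first phase (K3 = 12, k3 = 0.0069 s⁻¹)
    target → decomposed product (k4 = 0.017 s⁻¹)
    target → over-reaction product (k5 = 0.074 s⁻¹)
    substrate + target → side product (k6 = 0.10 M⁻¹ s⁻¹)

substrate 0.10 M; reagent in the second phase 0.0900 M; time 1.0 min; volume of the second phase over the first 1.0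

- percentages count the substrate that a species holds: one side product counts as two
- target is meant together with its product in the second phase
- in the second phase: reagent in the second phase, product in the second phase; everything else is in the first
- charges count per volume of the first phase; a concentration in a rate is the amount of a species over the volume of its own phase; every rate counts per litre of the first phase
- run time (flask): 1.0 min

- amount of target and product in the second phase together at 1.0 min, in percent of the substrate charged
- the change that raises the amount of target and product in the second phase together at 1.0 min, in percent of the substrate charged most ("none" if none brings more than 2 percentage points) (delta / beta / epsilon / none)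
- amount of target and product in the second phase together at 1.0 min, in percent of the substrate charged, after beta

I follow one molecule through the flask. Reagent leaves the second phase at 0.0256 s⁻¹, and in the first phase substrate catches it at 1.10 s⁻¹, much faster than the 0.046 s⁻¹ at which it returns. So transfer out of the second phase is the rate-limiting step, and with substrate as charged I take the reagent to drain at about 0.0245 s⁻¹. By 1.0 min I reckon that as about 0.0693 M of target made.

A target molecule then stands at a fork. It can cross into the second phase, decompose or over-react, and together these take it with a lifetime of 10.2 s. The side step, at 0.0100 s⁻¹ with substrate as charged, is slower, and I set it aside for this count, which lifts the count a little. The escape chance, the transfer coefficient of the target over the sum of those first-order exits, is 7.05%.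

I count the target in two ways. In the first way I take the molecules born within the last lifetime as still standing, which is 0.00588 M, and the older ones as forked, and that gives 10.4%. The second way takes the present feed times the lifetime, 0.00518 M, with the same fork, and gives 9.70%. The second way cheats a little, because the feed falls by about a quarter within a lifetime, so I keep the first.

Doubling the target's transfer coefficient lifts the escape chance to 13.2%, and the same count gives about 13.9%. Doubling the reagent's transfer coefficient drains it, by my reckoning, at 0.0472 s⁻¹ and gives about 9.02%. With the reagent doubled, my count stops, since that charge exceeds the substrate charged.

The forecast gives 10.1% (9.3% to 10.9%), chooses epsilon, and puts beta at 9.4% (8.5% to 10.3%). Its ground: “Only the second phase protects product”.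

The simulation gives 10.3%, chooses epsilon with a gain of 3 percentage points, and gives 9.76% after beta, above my 9.02%. At 1.00 min the flask holds 3.95% as product in the second phase, 9.90% as decomposed product and 43.1% as over-reaction product. The second-phase share of these is 6.94%, against the escape chance of 7.05%.

The escape chance holds no substrate, so I carry it to the neighbouring flask with 0.25 M of substrate. There 3.70% of decomposed product and 16.1% of over-reaction product imply 1.50% in the second phase. The computed amount is 1.47%.

The constants are assumed; the result is computed.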